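**Assumption:** the target has no stereocentre and is achiral; its only stereo-element is the (E)-C4=C5 double bond, so "single enantiomer" is read as the single (E)-isomer.

**Retrosynthetic overview**
- The (E)-enone is traced back to a β-hydroxy ketone (dehydration), whose C4–C5 bond is cut by a crossed aldol between the methyl-side lithium enolate of O-silylated zingerone and an O-silylated 3-(syringyl)propanal.
- The ketone fragment is zingerone, silylated once; the aldehyde fragment comes from syringaldehyde by silylation, Wittig two-carbon extension, hydrogenation, reduction and oxidation.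
- No ring is formed: both benzene rings are carried intact from zingerone and syringaldehyde.
- Both phenols travel as TBS ethers and are cleaved last with buffered fluoride, which leaves the enone untouched.

**Step 1**
Reactants: 1 zingerone [4-(4-hydroxy-3-methoxyphenyl)butan-2-one]
Product: 2 4-[4-(tert-butyldimethylsilyloxy)-3-methoxyphenyl]butan-2-one
Conditions: TBSCl (1.2 equiv), imidazole (2.5 equiv), DMF, rt
Reagents that add atoms: tert-butyldimethylsilyl chloride, CC(C)(C)[Si](C)(C)Cl
Why: Imidazole-promoted O-silylation of the phenol (silyl ether protection) masks the acidic OH so that one equivalent of base later gives only the ketone enolate.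

**Step 2**
Reactants: 3 syringaldehyde (4-hydroxy-3,5-dimethoxybenzaldehyde)
Product: 4 4-(tert-butyldimethylsilyloxy)-3,5-dimethoxybenzaldehyde
Conditions: TBSCl (1.3 equiv), imidazole (2.5 equiv), DMF, rt → 40 °C
Reagents that add atoms: tert-butyldimethylsilyl chloride, CC(C)(C)[Si](C)(C)Cl
Why: The acidic para-formyl phenol is silylated cleanly under standard imidazole conditions (silyl ether protection) despite the two flanking methoxy groups.

**Step 3**
Reactants: 4 4-(tert-butyldimethylsilyloxy)-3,5-dimethoxybenzaldehyde; 5 ethyl (triphenylphosphoranylidene)acetate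
Product: 6 ethyl (E)-3-[4-(tert-butyldimethylsilyloxy)-3,5-dimethoxyphenyl]prop-2-enoate
Conditions: 5 (1.2 equiv), toluene, 90 °C
Reagents that add atoms: none
Why: Wittig olefination with a stabilised ylide runs under neutral conditions that spare the aryl silyl ether and gives the (E)-cinnamate, whose geometry is irrelevant because the alkene is hydrogenated next.

**Step 4**
Reactants: 6 ethyl (E)-3-[4-(tert-butyldimethylsilyloxy)-3,5-dimethoxyphenyl]prop-2-enoate
Product: 7 ethyl 3-[4-(tert-butyldimethylsilyloxy)-3,5-dimethoxyphenyl]propanoate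
Conditions: H2 (1 atm), 10% Pd/C, EtOAc, rt
Reagents that add atoms: none
Why: Catalytic hydrogenation saturates the conjugated alkene without touching the ester, the arene or (in EtOAc, not MeOH) the silyl ether.

**Step 5**
Reactants: 7 ethyl 3-[4-(tert-butyldimethylsilyloxy)-3,5-dimethoxyphenyl]propanoate
Product: 8 3-[4-(tert-butyldimethylsilyloxy)-3,5-dimethoxyphenyl]propan-1-ol
Conditions: DIBAL-H (2.5 equiv), CH2Cl2, −78 → 0 °C; aq. Rochelle salt work-up
Reagents that add atoms: none
Why: Full hydride reduction of the ester to the primary alcohol is more dependable than stopping at the aldehyde, and DIBAL-H at low temperature leaves the aryl silyl ether intact.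

**Step 6**
Reactants: 8 3-[4-(tert-butyldimethylsilyloxy)-3,5-dimethoxyphenyl]propan-1-ol
Product: 9 3-[4-(tert-butyldimethylsilyloxy)-3,5-dimethoxyphenyl]propanal
Conditions: Dess–Martin periodinane (1.2 equiv), CH2Cl2, 0 °C → rt; used promptly after a short silica plug
Reagents that add atoms: none
Why: Dess–Martin oxidation converts the primary alcohol to the aldehyde under mild, near-neutral conditions without over-oxidation or silyl loss.

**Step 7**
Reactants: 2 4-[4-(tert-butyldimethylsilyloxy)-3-methoxyphenyl]butan-2-one; 9 3-[4-(tert-butyldimethylsilyloxy)-3,5-dimethoxyphenyl]propanal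
Product: 11 (±)-1-[4-(tert-butyldimethylsilyloxy)-3-methoxyphenyl]-7-[4-(tert-butyldimethylsilyloxy)-3,5-dimethoxyphenyl]-5-hydroxyheptan-3-one, via lithium enolate 10 (not isolated)
Conditions: LDA (1.15 equiv), THF, −78 °C, 2 (1.1 equiv) added dropwise, 45 min; then 9 (1.0 equiv), −78 °C, 1 h; AcOH in THF quench at −78 °C
Reagents that add atoms: lithium diisopropylamide, CC(C)N([Li])C(C)C (its lithium is carried only by intermediate 10)
Why: LDA at −78 °C removes a methyl proton of the methyl ketone kinetically, and the preformed lithium enolate adds to the aldehyde in a directed crossed aldol addition faster than proton exchange; the new carbinol centre forms racemic, which does not matter because step 8 removes it.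

**Step 8**
Reactants: 11 (±)-1-[4-(tert-butyldimethylsilyloxy)-3-methoxyphenyl]-7-[4-(tert-butyldimethylsilyloxy)-3,5-dimethoxyphenyl]-5-hydroxyheptan-3-one
Product: 13 (E)-1-[4-(tert-butyldimethylsilyloxy)-3-methoxyphenyl]-7-[4-(tert-butyldimethylsilyloxy)-3,5-dimethoxyphenyl]hept-4-en-3-one, via β-keto mesylate 12 (not isolated)
Conditions: MsCl (1.5 equiv), Et3N (4 equiv), CH2Cl2, 0 °C → rt
Reagents that add atoms: methanesulfonyl chloride, CS(=O)(=O)Cl (its atoms are carried only by intermediate 12)
Why: O-mesylation of the β-hydroxy ketone followed by Et3N-induced E1cB elimination gives the conjugated enone, and the trans arrangement of the two chains makes the (E)-isomer the strongly favoured product, which sets the only stereo-element of the target.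

**Step 9**
Reactants: 13 (E)-1-[4-(tert-butyldimethylsilyloxy)-3-methoxyphenyl]-7-[4-(tert-butyldimethylsilyloxy)-3,5-dimethoxyphenyl]hept-4-en-3-one
Product: 14 (E)-1-(4-hydroxy-3-methoxyphenyl)-7-(4-hydroxy-3,5-dimethoxyphenyl)hept-4-en-3-one
Conditions: TBAF (2.4 equiv), AcOH (2.6 equiv), THF, 0 °C
Reagents that add atoms: none
Why: Fluoride-mediated desilylation cleaves both aryl silyl ethers within minutes, and the acetic acid buffer protonates the phenoxides so the (E)-enone is neither isomerised nor attacked in a conjugate addition.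

**Compound list**
1 | zingerone, 4-(4-hydroxy-3-methoxyphenyl)butan-2-one | CC(=O)CCc1ccc(O)c(OC)c1 | starting material
2 | 4-[4-(tert-butyldimethylsilyloxy)-3-methoxyphenyl]butan-2-one | CC(=O)CCc1ccc(O[Si](C)(C)C(C)(C)C)c(OC)c1 | intermediate
3 | syringaldehyde, 4-hydroxy-3,5-dimethoxybenzaldehyde | COc1cc(C=O)cc(OC)c1O | starting material
4 | 4-(tert-butyldimethylsilyloxy)-3,5-dimethoxybenzaldehyde | COc1cc(C=O)cc(OC)c1O[Si](C)(C)C(C)(C)C | intermediate
5 | ethyl (triphenylphosphoranylidene)acetate | CCOC(=O)C=P(c1ccccc1)(c1ccccc1)c1ccccc1 | starting material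
6 | ethyl (E)-3-[4-(tert-butyldimethylsilyloxy)-3,5-dimethoxyphenyl]prop-2-enoate | CCOC(=O)/C=C/c1cc(OC)c(O[Si](C)(C)C(C)(C)C)c(OC)c1 | intermediate
7 | ethyl 3-[4-(tert-butyldimethylsilyloxy)-3,5-dimethoxyphenyl]propanoate | CCOC(=O)CCc1cc(OC)c(O[Si](C)(C)C(C)(C)C)c(OC)c1 | intermediate
8 | 3-[4-(tert-butyldimethylsilyloxy)-3,5-dimethoxyphenyl]propan-1-ol | OCCCc1cc(OC)c(O[Si](C)(C)C(C)(C)C)c(OC)c1 | intermediate
9 | 3-[4-(tert-butyldimethylsilyloxy)-3,5-dimethoxyphenyl]propanal | O=CCCc1cc(OC)c(O[Si](C)(C)C(C)(C)C)c(OC)c1 | intermediate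
10 | lithium 4-[4-(tert-butyldimethylsilyloxy)-3-methoxyphenyl]but-1-en-2-olate, the kinetic lithium enolate of 2, not isolated | [Li]OC(=C)CCc1ccc(O[Si](C)(C)C(C)(C)C)c(OC)c1 | intermediate
11 | (±)-1-[4-(tert-butyldimethylsilyloxy)-3-methoxyphenyl]-7-[4-(tert-butyldimethylsilyloxy)-3,5-dimethoxyphenyl]-5-hydroxyheptan-3-one (racemic) | COc1cc(CCC(=O)CC(O)CCc2cc(OC)c(O[Si](C)(C)C(C)(C)C)c(OC)c2)ccc1O[Si](C)(C)C(C)(C)C | intermediate
12 | (±)-1-[4-(tert-butyldimethylsilyloxy)-3,5-dimethoxyphenyl]-7-[4-(tert-butyldimethylsilyloxy)-3-methoxyphenyl]-5-oxoheptan-3-yl methanesulfonate (racemic), not isolated | COc1cc(CCC(=O)CC(OS(C)(=O)=O)CCc2cc(OC)c(O[Si](C)(C)C(C)(C)C)c(OC)c2)ccc1O[Si](C)(C)C(C)(C)C | intermediate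
13 | (E)-1-[4-(tert-butyldimethylsilyloxy)-3-methoxyphenyl]-7-[4-(tert-butyldimethylsilyloxy)-3,5-dimethoxyphenyl]hept-4-en-3-one | COc1cc(CCC(=O)/C=C/CCc2cc(OC)c(O[Si](C)(C)C(C)(C)C)c(OC)c2)ccc1O[Si](C)(C)C(C)(C)C | intermediate
14 | (E)-1-(4-hydroxy-3-methoxyphenyl)-7-(4-hydroxy-3,5-dimethoxyphenyl)hept-4-en-3-one (CID5317592) | COc1cc(CCC(=O)/C=C/CCc2cc(OC)c(O)c(OC)c2)ccc1O | target

**Totals**
Total step count: 9. Longest linear sequence: 8 steps (steps 2–9, from syringaldehyde 3 to target 14); step 1 is a one-step side branch that joins at step 7.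

**Steps most likely to fail, each with a fallback**

Step 7 (crossed aldol). The risks are proton transfer to the enolisable aldehyde 9, self-aldol of 9 and retro-aldol on warming. The fallback sets out from 2 and comes back at 11. The kinetic enolate of 2 (LDA, THF, −78 °C) is trapped with TMSCl to give the trimethylsilyl enol ether {4-[4-(tert-butyldimethylsilyloxy)-3-methoxyphenyl]but-1-en-2-yl}oxytrimethylsilane F1. This is then joined to aldehyde 9 in a Lewis-acid-mediated Mukaiyama aldol addition (BF3·OEt2, CH2Cl2, −78 °C). No basic enolate ever meets the aldehyde, and aqueous work-up gives 11.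

Step 8 (dehydration). The risks are incomplete elimination, partial loss of an aryl silyl ether, or retro-aldol of 11 under base. The fallback sets out from 11 and comes back at 14, so it also bypasses step 9. Both silyl groups are removed first (TBAF/AcOH, THF, 0 °C) to give the free bisphenolic aldol (±)-5-hydroxy-1-(4-hydroxy-3-methoxyphenyl)-7-(4-hydroxy-3,5-dimethoxyphenyl)heptan-3-one F2. This is then dehydrated under acid catalysis (cat. p-TsOH, toluene, 80 °C) through the enol, as in the gingerol-to-shogaol conversion, to give the (E)-enone 14 directly.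

Step 6 (oxidation to the aldehyde). The risk is that the electron-rich, enolisable aldehyde 9 degrades during oxidation or isolation. The fallback sets out from 7 and comes back at 9, replacing steps 5 and 6. Ester 7 is treated with MeNH(OMe)·HCl and i-PrMgCl (THF, −20 °C) to give the Weinreb amide 3-[4-(tert-butyldimethylsilyloxy)-3,5-dimethoxyphenyl]-N-methoxy-N-methylpropanamide F3. This is reduced with DIBAL-H (THF, −78 °C); the chelated tetrahedral intermediate releases aldehyde 9 only on work-up, so there is no oxidation step and no over-reduction.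

**Further compounds**
F1 | step 7 | {4-[4-(tert-butyldimethylsilyloxy)-3-methoxyphenyl]but-1-en-2-yl}oxytrimethylsilane | C=C(O[Si](C)(C)C)CCc1ccc(O[Si](C)(C)C(C)(C)C)c(OC)c1
F2 | step 8 | (±)-5-hydroxy-1-(4-hydroxy-3-methoxyphenyl)-7-(4-hydroxy-3,5-dimethoxyphenyl)heptan-3-one (racemic) | COc1cc(CCC(=O)CC(O)CCc2cc(OC)c(O)c(OC)c2)ccc1O
F3 | step 6 | 3-[4-(tert-butyldimethylsilyloxy)-3,5-dimethoxyphenyl]-N-methoxy-N-methylpropanamide | CON(C)C(=O)CCc1cc(OC)c(O[Si](C)(C)C(C)(C)C)c(OC)c1
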